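Look first at how fast the product still rises. In Friday's flask you have followed one charge of substrate with a trace of free enzyme, and you must say what stands at 8.0 d and which option to take then.

the same everywhere: substrate 0.10 M; free enzyme 5.6 × 10⁻⁴ mol%

|  | temperature | remark | time |
|---|---|---|---|
| Friday's | 40 °C | the very flask that is asked about, followed so far |  |
| Monday's | 46 °C | run made earlier |  |
| flask | 40 °C |  | 8.0 d |

| run | time / d | product / % |
|---|---|---|
| Friday's | 1.25 | 24.3 |
| Friday's | 2.50 | 32.4 |
| Friday's | 4.00 | 37.2 |
| Friday's | 5.00 | 39.0 |
| Friday's | 6.00 | 39.3 |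
| Monday's | 1.25 | 28.0 |
| Monday's | 2.50 | 34.2 |
| Monday's | 4.00 | 37.7 |
| Monday's | 5.00 | 38.8 |
| Monday's | 6.00 | 39.0 |

(standard deviation of a reading: 1 percentage point)

- theta: at 8.0 d raise the temperature by 20 K, then wait 2.5 d
- eta: at 8.0 d take out 90% of the product then present, then wait 2.5 d
- alpha: at 8.0 d add free enzyme, 100% of the amount charged, then wait 2.5 d
- delta: change nothing and wait 2.5 d more

- product, in percent of the substrate first charged, at 8.0 d
- which option adds most product ("none" when 2 percentage points or less is all one gets) (theta / eta / alpha / delta / none)
- product present, with what was taken out counted in, in percent of the substrate first charged, after theta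
- product present, with what was taken out counted in, in percent of the substrate first charged, after alpha

- product taken out counts as made
- steps under discussion: free enzyme -> unfolded enzyme; substrate + free enzyme -> product + free enzyme; 2 free enzyme <-> resting dimer; substrate <-> dormant form
- additions bring no volume worth counting

Count the charge as one whole. At 6.00 d Friday's product reads 39.3%, so 60.7% of the charge is still something other than product. You cannot yet tell what end this flask is heading for, but you can ask how fast it still moves. Call the late slope, the usual term being residual rate, the fraction of the charge turned into product per day over the last readings, here from 4.00 d to 6.00 d: 0.0105 d⁻¹. Over the first 1.25 d Friday's flask made 0.194 d⁻¹, so it has slowed greatly. The slope rests on a rise of 2.1 percentage points against a scatter of 1 point on each reading, so it is a rough reading. Monday's run, at 46 °C, gives a late slope of 0.00650 d⁻¹, lower than Friday's.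

My reckoning carries the slope forward from the last reading, which puts Friday's flask at 41.4% at 8.0 d. Waiting 2.5 d more then gains 2.6 points. I book theta at that same gain, because Monday's late slope is lower than Friday's, which gives about 44.0%. Eta I book the same, for want of a reading that speaks for it. For alpha I let the rate follow the working enzyme and take the slope as doubled, so it gains 5.2 points, more than waiting, and reaches about 46.6%. My choice is alpha.

The forecast gives 39.7% (38.8% to 40.8%), 40.2% after theta, 58% after alpha and alpha as best, saying "Waiting or heating gives almost nothing".

Friday's flask gives 41.3% at 8.0 d. The best option is alpha, which adds 7.1 points and reaches 48.4%; theta reaches 42.7%, and waiting adds 1.5 points.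

    free enzyme → unfolded enzyme (k = 2.10 × 10⁻⁴ h⁻¹, Ea = 282 kJ mol⁻¹)
    substrate + free enzyme → product + free enzyme, rate k2*[substrate]*[free enzyme]/(1 + ([substrate]/Km2) + ([product]/Kp2)) (0.160 M, 0.0800 M, k = 56000 M⁻¹ h⁻¹, Ea = 49.0 kJ mol⁻¹)
    2 free enzyme ⇌ resting dimer (K = 3.30 × 10⁸ M⁻¹, k = 51000 M⁻¹ h⁻¹, Ea = 50.0 kJ mol⁻¹, ΔH = −1.00 kJ mol⁻¹)
    substrate ⇌ dormant form (K = 2.60, k = 0.00990 h⁻¹, Ea = 105 kJ mol⁻¹, ΔH = −70.0 kJ mol⁻¹)
    (constants at 40 °C)

So Friday's flask has not come to rest at 8.0 d. In the alpha flask product rose by 0.0284 d⁻¹ after the dose, above the doubled late slope of 0.0210 d⁻¹. Left alone, Friday's flask slows further: its mean slope from 8.0 d to 80.0 d is 0.00286 d⁻¹, below the 0.0105 d⁻¹ read from the run. Over that long wait this small slope still adds 21 points. At 80.0 d the product stands at 61.9%, with substrate at 10.1% and dormant form at 28.0%.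

The data stem from a simulated flask on assumed constants; scatter was added.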